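Early on, in both earlier runs, the target climbs nearly in a straight line from solid substrate that starts wholly undissolved, so I read that slope as an early rate constant, the share of the charge turned into target per hour. It is 0.0647 h⁻¹ from the first reading of the eta run at 31 °C and 0.00587 h⁻¹ from the last reading of the zeta run at 6 °C, both carrying the scatter, and since these two runs also differ in charge, 30 mM against 13 mM, it is my assumption, not a reading, that temperature carries the difference when I say that the logarithm of the constant rises by 0.0960 K⁻¹.

| flask | solid substrate | temperature | remark | time |
|---|---|---|---|---|
| zeta | 13 mM | 6 °C | run made earlier |  |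
| eta | 30 mM | 31 °C | run made earlier |  |
| west | 20 mM | 10 °C |  | 12 h |
| east | 20 mM | 25 °C |  | 12 h |
| north-east | 20 mM | −5 °C |  | 12 h |
| south | 20 mM | 40 °C |  | 12 h |

| run | time / h | target / % |
|---|---|---|
| zeta | 4.00 | 2.1 |
| zeta | 8.00 | 4.5 |
| zeta | 10.0 | 7.8 |
| zeta | 15.0 | 8.8 |
| eta | 1.33 | 8.6 |
| eta | 3.00 | 18.8 |
| eta | 4.00 | 22.5 |
| eta | 5.00 | 25.0 |

(each reading ± 1 percentage point)

- the flask that comes out highest in amount of target, in percent of the solid substrate charged, or "all alike" when all lie within 1.5 percentage points (west / east / north-east / south / all alike)
- target at the end, in percent of the solid substrate charged, west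
- target at the end, in percent of the solid substrate charged, east
- target at the end, in percent of the solid substrate charged, north-east
- target at the end, in percent of the solid substrate charged, south

- given per volume of solution although it is solid: solid substrate
- at the start none of the solid substrate is in solution
- what has only dissolved of solid substrate counts as not reacted

With that slope I count turnovers: south, at 40 °C for 12 h, comes to 1.84, and this turnover count, the early constant times the time, or dimensionless time, tells me how far along a run stands. The middle of a run shows in the eta run, where the last reading at 5.00 h has a count of 0.323, so a straight line would stand at 32.3% of the charge, but I read 25.0%, a gap wider than the scatter, and the target is falling behind for a reason the readings do not name.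

For the end I count north-east at 0.0245 and west at 0.103, low enough that I take the target as the count itself, 2.45% and 10.3%. East, at 0.436, lies past the last eta reading, and with the same proportional shortfall I reckon 33.7%. South has a count 5.70 times that of the last eta reading and above one, so the straight line overruns the charge, and the readings, which stop at the count of 0.323, do not tell me whether the target in south rests on a plateau or is being consumed; east is the highest flask I can reckon, so I name it, and I give south no number.

The forecast differs: it gives west 9.5%, east 26%, north-east 2% and south 33%, names south as highest, and calls south “fast, so it reaches the plateau”.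

The flasks give east as highest at 31.5%, with west at 10.5%, north-east at 1.06% and south at 3.08%.

starting material ⇌ target (K = 1.10, k = 0.0950 h⁻¹, Ea = 99.0 kJ mol⁻¹, ΔH = −46.0 kJ mol⁻¹); starting material ⇌ third isomer (K = 16.0, k = 0.00960 h⁻¹, Ea = 97.0 kJ mol⁻¹, ΔH = −29.0 kJ mol⁻¹); target → over-reaction product (k = 0.0390 h⁻¹, Ea = 99.0 kJ mol⁻¹); solid substrate ⇌ starting material, rate k4*(cs4 - [starting material]) while solid is left; crystals form when [starting material] > cs4 (solubility = 17.0 mM, k = 1.80 h⁻¹); starting material ⇌ isomer of the product (K = 18.0, k = 0.0170 h⁻¹, Ea = 111 kJ mol⁻¹, ΔH = −34.0 kJ mol⁻¹); (constants at 25 °C) At 12.0 h south holds 40.1% of the isomer of the product beside 3.08% of target, and that is what a count of 1.84 came to. The repeat of north-east at 20 °C counts 0.270, below the 0.436 of east, and it ends at 29.5% of target.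

(Readings and results are simulated with made-up constants.)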